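Hanultarin is the mono-ferulate of (2R,3R)-secoisolariciresinol. After the ester C–O bond is cut, the C2-symmetric core is disconnected at C2–C7 and C3–C7′. The feature used is the 1,4-dioxygenated butane chain: its inner carbons C2 and C3 are the only stereocentres, each is tied through one benzylic carbon to a guaiacyl ring (rings A and B), and each becomes enolisable once C1 and C4 are raised to the acyl level. A two-directional Evans alkylation therefore installs both arylmethyl arms and both stereocentres in one operation. Its precursor is succinic acid capped at both ends by (R)-4-benzyloxazolidinone, and the electrophile is a silyl-protected vanillyl bromide.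

Key step: step 5

Remarks and assumptions
- Labels: the butane chain is C1–C4, with C1 carrying the ester oxygen in the target. C7 (on C2) and C7′ (on C3) are the benzylic carbons. Rings A and B are the guaiacyl rings and ring C is the feruloyl ring.
- Configuration: the target SMILES reads R at both C2 and C3. The priority order C1 > C3 > C7 > H is the same in imide, diol and ester, so the descriptor does not change after the key step.
- Auxiliary sense: the (R)-auxiliary is the correct one. The incoming C7 ranks below the resident C3, so the descriptor is opposite to that of the familiar propionate/benzyl bromide case, although the facial sense is the same.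
- Protection: all three phenols carry TBS groups. Acetal protection was rejected because bromide formation, acid activation and final acidic cleavage would each expose an acid-labile group or the ester to acid. With TBS, the ferulic acid partner needs one operation and the end game is one buffered fluoride step.
- Assumption: NaN(SiMe3)2 brings both imide termini to the enolate stage at −78 °C, at the latest once the first alkylation has occurred.

Step 1
Reactants: 1 vanillin
Product: 2 4-[(tert-butyldimethylsilyl)oxy]-3-methoxybenzaldehyde
Conditions: TBSCl, imidazole, CH2Cl2, 0 °C to rt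
Reagents that add atoms: tert-butyldimethylsilyl chloride, CC(C)(C)[Si](C)(C)Cl
Why: Imidazole-mediated O-silylation of the single phenol is routine, and the aryl silyl ether tolerates the hydride, amide-base and carbodiimide steps ahead while leaving under buffered fluoride at the end.

Step 2
Reactants: 2 4-[(tert-butyldimethylsilyl)oxy]-3-methoxybenzaldehyde
Product: 3 {4-[(tert-butyldimethylsilyl)oxy]-3-methoxyphenyl}methanol
Conditions: NaBH4, MeOH–THF, 0 °C
Reagents that add atoms: none
Why: Borohydride reduction of an aryl aldehyde to the benzylic alcohol is fast at 0 °C, so the aryl silyl ether is not exposed to methoxide for long and no other reducible group is present.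

Step 3
Reactants: 3 {4-[(tert-butyldimethylsilyl)oxy]-3-methoxyphenyl}methanol
Product: 4 [4-(bromomethyl)-2-methoxyphenoxy](tert-butyl)dimethylsilane
Conditions: CBr4, PPh3, CH2Cl2, 0 °C
Reagents that add atoms: carbon tetrabromide, BrC(Br)(Br)Br
Why: The Appel reaction turns the primary benzylic alcohol into the bromide under neutral conditions, which avoids the HBr that phosphorus or hydrogen halide reagents would release onto an acid-sensitive, electron-rich benzylic system, and the bromide is passed through a short silica plug and used at once.

Step 4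
Reactants: 5 (4R)-4-benzyl-1,3-oxazolidin-2-one (2 equiv); 6 succinyl chloride
Product: 8 1,4-bis[(4R)-4-benzyl-2-oxo-1,3-oxazolidin-3-yl]butane-1,4-dione, via N-lithio oxazolidinone 7 (not isolated)
Conditions: n-BuLi, THF, −78 °C; then 6 (0.5 equiv, freshly distilled), −78 to 0 °C
Reagents that add atoms: none
Why: N-Acylation of the lithiated oxazolidinone by an acid chloride is the standard way to Evans imides, both acyl chloride termini react alike, and the auxiliary stereocentres are spectators.

Step 5
Reactants: 8 1,4-bis[(4R)-4-benzyl-2-oxo-1,3-oxazolidin-3-yl]butane-1,4-dione; 4 [4-(bromomethyl)-2-methoxyphenoxy](tert-butyl)dimethylsilane (2.6 equiv)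
Product: 11 (2R,3R)-1,4-bis[(4R)-4-benzyl-2-oxo-1,3-oxazolidin-3-yl]-2,3-bis({4-[(tert-butyldimethylsilyl)oxy]-3-methoxyphenyl}methyl)butane-1,4-dione, via bis-sodium enolate 9 (not isolated), via monobenzylated sodium enolate 10 (not isolated)
Conditions: NaN(SiMe3)2 (2.3 equiv), degassed THF, −78 °C; then 4 in THF, −78 to −40 °C; AcOH–THF quench at −40 °C
Reagents that add atoms: none
Why: NaN(SiMe3)2 removes one proton each from C2 and C3 to give the doubly sodium-chelated (Z,Z)-bis-enolate 9 (should the second deprotonation lag, the base still present completes it once the first bond is made, which leads through the same enolate 10), and each enolate carbon then displaces bromide from 4 in an SN2 step, forming C2–C7 and then C3–C7′. The closest known reaction type is the Evans alkylation of N-acyloxazolidinone sodium enolates by benzylic halides, together with the alkylation of vicinal succinate dianions; it is merely run at both ends of one substrate, and no ring is closed. C2 is controlled by the 4-benzyl group of the auxiliary on C1, which covers one face of the rigid chelate so that C7 enters from the other face and gives R, and C3 is controlled in the same way by the identical auxiliary on C4, again giving R. In enolate 10, A1,3 strain should turn the C2–H bond into the enolate plane, which places the bulky C1 imide on the face that the auxiliary already blocks and only the slim C7 methylene on the open face, so the resident centre is not expected to oppose the auxiliary. The step needs C- over O-alkylation, one alkylation per carbon and no epimerisation: the soft benzylic bromide secures the first, and allylic strain in the product imide, which keeps each new tertiary C–H out of alignment with its carbonyl, secures the other two. A facial error at either end ends up mainly in the (2R,3S) diastereomer, which the auxiliaries make separable by chromatography or crystallisation, so the isolated C2-symmetric product should be of upgraded enantiomeric purity after auxiliary removal.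

Step 6
Reactants: 11 (2R,3R)-bis-imide from step 5
Product: 12 (2R,3R)-2,3-bis({4-[(tert-butyldimethylsilyl)oxy]-3-methoxyphenyl}methyl)butane-1,4-diol
Conditions: LiBH4, MeOH (5 equiv each), THF–Et2O, 0 °C to rt; then aq. potassium sodium tartrate
Reagents that add atoms: none
Why: Reductive removal of Evans auxiliaries with LiBH4 activated by methanol delivers hydride to the exocyclic imide carbonyls and takes C1 and C4 straight to the primary alcohols, while C2 and C3 are never enolised, the aryl silyl ethers are inert to borohydride and the auxiliary is recovered.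

Step 7
Reactants: 13 (E)-ferulic acid
Product: 15 (E)-3-{4-[(tert-butyldimethylsilyl)oxy]-3-methoxyphenyl}prop-2-enoic acid, via bis-silylated ferulate 14 (not isolated)
Conditions: TBSCl (2.5 equiv), imidazole, DMF, rt; then AcOH–THF–H2O, rt
Reagents that add atoms: tert-butyldimethylsilyl chloride, CC(C)(C)[Si](C)(C)Cl
Why: Exhaustive silylation followed by mild aqueous acid exploits the far greater lability of a silyl ester compared with an aryl silyl ether, so that only the carboxyl group is set free and the E-alkene is untouched.

Step 8
Reactants: 12 (2R,3R)-diol from step 6; 15 O-TBS-ferulic acid (0.8 equiv)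
Product: 16 (2R,3R)-4-hydroxy-2,3-bis({4-[(tert-butyldimethylsilyl)oxy]-3-methoxyphenyl}methyl)butyl (E)-3-{4-[(tert-butyldimethylsilyl)oxy]-3-methoxyphenyl}prop-2-enoate
Conditions: DCC, DMAP (cat.), CH2Cl2, 0 °C to rt, 15 added slowly to 12, light excluded
Reagents that add atoms: none
Why: Steglich esterification couples a primary alcohol under neutral conditions, the two hydroxyls of the C2-symmetric diol are homotopic so that mono-acylation can give only one compound (even an acyl shift would be degenerate), and keeping the acid as the limiting partner added slowly holds back the second acylation while unreacted diol is recovered by chromatography.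

Step 9
Reactants: 16 tris-O-TBS hanultarin
Product: 17 hanultarin
Conditions: Bu4NF (3.3 equiv), AcOH (4 equiv), THF, 0 °C
Reagents that add atoms: none
Why: Fluoride cleaves aryl silyl ethers within minutes, and the acetic acid buffer keeps the liberated phenols protonated so that the cinnamate ester, the E-alkene and the two stereocentres are left alone.

Compound list
1 | vanillin | COc1cc(C=O)ccc1O | starting material
2 | 4-[(tert-butyldimethylsilyl)oxy]-3-methoxybenzaldehyde | COc1cc(C=O)ccc1O[Si](C)(C)C(C)(C)C | intermediate
3 | {4-[(tert-butyldimethylsilyl)oxy]-3-methoxyphenyl}methanol | COc1cc(CO)ccc1O[Si](C)(C)C(C)(C)C | intermediate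
4 | [4-(bromomethyl)-2-methoxyphenoxy](tert-butyl)dimethylsilane | COc1cc(CBr)ccc1O[Si](C)(C)C(C)(C)C | intermediate
5 | (4R)-4-benzyl-1,3-oxazolidin-2-one | O=C1N[C@H](Cc2ccccc2)CO1 | starting material
6 | succinyl chloride | O=C(Cl)CCC(=O)Cl | starting material
7 | N-lithio-(4R)-4-benzyl-1,3-oxazolidin-2-one | O=C1N([Li])[C@H](Cc2ccccc2)CO1 | intermediate
8 | 1,4-bis[(4R)-4-benzyl-2-oxo-1,3-oxazolidin-3-yl]butane-1,4-dione | O=C(CCC(=O)N1[C@H](Cc2ccccc2)COC1=O)N1[C@H](Cc2ccccc2)COC1=O | intermediate
9 | disodium (1Z,3Z)-1,4-bis[(4R)-4-benzyl-2-oxo-1,3-oxazolidin-3-yl]buta-1,3-diene-1,4-diolate | [Na]O/C(N1[C@H](Cc2ccccc2)COC1=O)=C\C=C(/O[Na])N1[C@H](Cc2ccccc2)COC1=O | intermediate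
10 | sodium (Z)-enolate at C3–C4 of the bis-imide already benzylated at C2 (C2 is R) | O=C(N1[C@H](Cc2ccccc2)COC1=O)[C@H](Cc1ccc(O[Si](C)(C)C(C)(C)C)c(OC)c1)/C=C(\O[Na])N1[C@H](Cc2ccccc2)COC1=O | intermediate
11 | (2R,3R)-1,4-bis[(4R)-4-benzyl-2-oxo-1,3-oxazolidin-3-yl]-2,3-bis({4-[(tert-butyldimethylsilyl)oxy]-3-methoxyphenyl}methyl)butane-1,4-dione | O=C(N1[C@H](Cc2ccccc2)COC1=O)[C@H](Cc1ccc(O[Si](C)(C)C(C)(C)C)c(OC)c1)[C@H](C(=O)N1[C@H](Cc2ccccc2)COC1=O)Cc1ccc(O[Si](C)(C)C(C)(C)C)c(OC)c1 | intermediate
12 | (2R,3R)-2,3-bis({4-[(tert-butyldimethylsilyl)oxy]-3-methoxyphenyl}methyl)butane-1,4-diol | OC[C@H](Cc1ccc(O[Si](C)(C)C(C)(C)C)c(OC)c1)[C@H](CO)Cc1ccc(O[Si](C)(C)C(C)(C)C)c(OC)c1 | intermediate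
13 | (E)-ferulic acid | COc1cc(/C=C/C(=O)O)ccc1O | starting material
14 | tert-butyldimethylsilyl (E)-3-{4-[(tert-butyldimethylsilyl)oxy]-3-methoxyphenyl}prop-2-enoate | COc1cc(/C=C/C(=O)O[Si](C)(C)C(C)(C)C)ccc1O[Si](C)(C)C(C)(C)C | intermediate
15 | (E)-3-{4-[(tert-butyldimethylsilyl)oxy]-3-methoxyphenyl}prop-2-enoic acid | COc1cc(/C=C/C(=O)O)ccc1O[Si](C)(C)C(C)(C)C | intermediate
16 | (2R,3R)-4-hydroxy-2,3-bis({4-[(tert-butyldimethylsilyl)oxy]-3-methoxyphenyl}methyl)butyl (E)-3-{4-[(tert-butyldimethylsilyl)oxy]-3-methoxyphenyl}prop-2-enoate | COc1cc(/C=C/C(=O)OC[C@H](Cc2ccc(O[Si](C)(C)C(C)(C)C)c(OC)c2)[C@H](CO)Cc2ccc(O[Si](C)(C)C(C)(C)C)c(OC)c2)ccc1O[Si](C)(C)C(C)(C)C | intermediate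
17 | hanultarin, (2R,3R)-4-hydroxy-2,3-bis[(4-hydroxy-3-methoxyphenyl)methyl]butyl (E)-ferulate | COc1cc(/C=C/C(=O)OC[C@H](Cc2ccc(O)c(OC)c2)[C@H](CO)Cc2ccc(O)c(OC)c2)ccc1O | target

Total step count: 9. Longest linear sequence: 7 steps (steps 1, 2, 3, 5, 6, 8, 9, from vanillin to hanultarin).

Steps most likely to fail

Step 5. Several processes could spoil it.
- The second enolisation may stay incomplete, or the hindered second enolate may alkylate sluggishly.
- Facial selectivity may erode in the second alkylation.
- On warming, the enolate may take up the neighbouring imide acyl group or fragment by loss of the auxiliary.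

The fallback forms the central C2–C3 bond instead of the two benzylic bonds. It sets out from 15 and rejoins the route at 12.
- Hydrogenation of the cinnamic double bond (H2, Pd/C, EtOAc) would give 3-{4-[(tert-butyldimethylsilyl)oxy]-3-methoxyphenyl}propanoic acid F1.
- Pivaloyl chloride and Et3N would convert it into the mixed pivalic anhydride F2.
- In the same flask, F2 acylates commercial (4S)-4-benzyl-1,3-oxazolidin-2-one (LiCl, Et3N, THF) to give the 3-arylpropanoyl imide F3.
- Oxidative enolate homocoupling (LiN(iPr)2, THF, −78 °C, then CuCl2) is a known way to C2-symmetric 2,3-dibenzylsuccinyl bis-imides. Here the incoming group is C3, which outranks C7, so the (S)-auxiliary is the one that leads to the (2R,3R)-bis-imide F4.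
- Reduction of F4 under the conditions of step 6 would give 12.

Step 6. Both acyl carbonyls are flanked by branched carbons. Hydride may therefore attack the ring carbonyl and open the oxazolidinone instead of releasing it, and long reaction times could cost an aryl silyl group. The fallback separates cleavage from reduction. It sets out from 11 and rejoins at 12.
- LiSEt (EtSH, n-BuLi, THF, 0 °C) is a soft nucleophile known to attack only the exocyclic carbonyl of hindered imides. It would give the S,S′-diethyl bis(thioester) F5.
- The unhindered, activated thioester groups of F5 are then reduced by LiBH4 in THF–EtOH at 0 °C to 12.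

Step 8. Over-acylation may leave a statistical distribution of diol, monoester and diester, and rearrangement of the activated acid to an unreactive N-acylurea may lower conversion. The fallback replaces statistical control by template control. It sets out from 12 and 15 and rejoins at 16.
- Heating 12 with Bu2SnO in toluene with azeotropic removal of water would give the cyclic dibutylstannylene acetal F6.
- Acid 15 would be converted under neutral conditions by 1-chloro-N,N,2-trimethylprop-1-en-1-amine (CH2Cl2, 0 °C) into O-TBS-feruloyl chloride F7.
- One equivalent of F7 acylates one tin-bound oxygen of F6. The remaining chlorostannyl alkoxide is much less nucleophilic, so the reaction should stop there, and aqueous work-up releases 16.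

Further compounds
F1 | step 5 | 3-{4-[(tert-butyldimethylsilyl)oxy]-3-methoxyphenyl}propanoic acid | COc1cc(CCC(=O)O)ccc1O[Si](C)(C)C(C)(C)C
F2 | step 5 | 3-{4-[(tert-butyldimethylsilyl)oxy]-3-methoxyphenyl}propanoic pivalic anhydride | COc1cc(CCC(=O)OC(=O)C(C)(C)C)ccc1O[Si](C)(C)C(C)(C)C
F3 | step 5 | (4S)-4-benzyl-3-(3-{4-[(tert-butyldimethylsilyl)oxy]-3-methoxyphenyl}propanoyl)-1,3-oxazolidin-2-one | COc1cc(CCC(=O)N2[C@@H](Cc3ccccc3)COC2=O)ccc1O[Si](C)(C)C(C)(C)C
F4 | step 5 | (2R,3R)-1,4-bis[(4S)-4-benzyl-2-oxo-1,3-oxazolidin-3-yl]-2,3-bis({4-[(tert-butyldimethylsilyl)oxy]-3-methoxyphenyl}methyl)butane-1,4-dione | O=C(N1[C@@H](Cc2ccccc2)COC1=O)[C@H](Cc1ccc(O[Si](C)(C)C(C)(C)C)c(OC)c1)[C@H](C(=O)N1[C@@H](Cc2ccccc2)COC1=O)Cc1ccc(O[Si](C)(C)C(C)(C)C)c(OC)c1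
F5 | step 6 | S,S′-diethyl (2R,3R)-2,3-bis({4-[(tert-butyldimethylsilyl)oxy]-3-methoxyphenyl}methyl)butanebis(thioate) | CCSC(=O)[C@H](Cc1ccc(O[Si](C)(C)C(C)(C)C)c(OC)c1)[C@H](C(=O)SCC)Cc1ccc(O[Si](C)(C)C(C)(C)C)c(OC)c1
F6 | step 8 | (5R,6R)-2,2-dibutyl-5,6-bis({4-[(tert-butyldimethylsilyl)oxy]-3-methoxyphenyl}methyl)-1,3,2-dioxastannepane | CCCC[Sn]1(CCCC)OC[C@H](Cc2ccc(O[Si](C)(C)C(C)(C)C)c(OC)c2)[C@@H](Cc2ccc(O[Si](C)(C)C(C)(C)C)c(OC)c2)CO1
F7 | step 8 | (E)-3-{4-[(tert-butyldimethylsilyl)oxy]-3-methoxyphenyl}prop-2-enoyl chloride | COc1cc(/C=C/C(=O)Cl)ccc1O[Si](C)(C)C(C)(C)C
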